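The numbering is that of labdane. The target is methyl (3R,5S,9S,10S,13R)-3,17-dihydroxylabd-7-en-15-oate, an ent-labdane with trans-fused rings A (C1–C5, C10) and B (C5–C10).
Enabling feature: the fusion bond C5–C10 and the bond C8–C9 stand 1,4 to each other across ring B. Cutting both opens rings A and B at once to a C5=C6–C7=C8 diene and a C9=C10 alkene still linked through C1–C4, and a temporary C11 ketone turns that alkene into a dienophile.
The acyclic trienone is cut further at C9–C11 (alkenylzinc plus acid chloride), C5=C6 (olefination), C3–C4 (aldol) and C10–C20 (carbometalation).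
Forward: the chain from C9 to C17 grows linearly from pent-4-yn-1-ol, the C11–C16 acyl unit is joined last, and both rings then close together in one cycloaddition. After that, C11 is deoxygenated and the 6-ene is shifted to C7=C8 through the C17 aldehyde.
Stereochemistry: C13 is bought with the half-ester and C3 comes from a reagent-controlled aldol. C5, C9 and C10 (plus a transient C8) are relayed from C3 and from the alkene geometries in the cycloaddition.
Key step: step 12

Assumption: with unbranched aliphatic aldehydes, the oxazaborolidinone from N-tosyl-L-valine is taken to direct attack to the Si face (3R here). If the sense proved opposite, N-tosyl-D-valine would be used and nothing else would change.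

Step 1
Reactants: 1 pent-4-yn-1-ol
Product: 3 (E)-5-iodo-4-methylpent-4-en-1-ol, via alkenylalane 2 (not isolated)
Conditions: Me3Al (3 equiv), Cp2ZrCl2 (0.25 equiv), CH2Cl2, 0 °C to rt; then I2, THF, −30 to 0 °C; aq. K2CO3
Reagents that add atoms: trimethylaluminium C[Al](C)C; iodine [I][I]
Why: Zirconium-catalysed Negishi carboalumination adds methyl (C20) and aluminium syn across the alkyne with aluminium at the terminus, and iodinolysis replaces aluminium with retention, so the E-iodide that later places C11 cis to C20 should result.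

Step 2
Reactants: 3 (E)-5-iodo-4-methylpent-4-en-1-ol
Product: 4 (E)-5-iodo-4-methylpent-4-enal
Conditions: TEMPO (0.1 equiv), PhI(OAc)2 (1.1 equiv), CH2Cl2, rt
Reagents that add atoms: none
Why: Oxoammonium-mediated (TEMPO) oxidation of a primary alcohol stops at the aldehyde and does not touch the alkenyl iodide.

Step 3
Reactants: 4 (E)-5-iodo-4-methylpent-4-enal; 5 1-methoxy-2-methyl-1-(trimethylsilyloxy)prop-1-ene
Product: 6 methyl (3R,6E)-3-hydroxy-7-iodo-2,2,6-trimethylhept-6-enoate
Conditions: N-tosyl-L-valine (1.1 equiv), BH3·THF (1.0 equiv), CH2Cl2, 0 °C to rt; then 4 and 5, −78 °C; pH 7 buffer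
Reagents that add atoms: none
Why: In this Kiyooka-type Mukaiyama aldol the aldehyde binds to boron of the valine-derived oxazaborolidinone on the side away from the isopropyl group and exposes its Si face to the ketene acetal in an open transition state, which should set C3 as R while forming C3–C4 and the gem-dimethyl carbon.

Step 4
Reactants: 6 methyl (3R,6E)-3-hydroxy-7-iodo-2,2,6-trimethylhept-6-enoate
Product: 7 methyl (3R,6E)-3-(tert-butyldimethylsilyloxy)-7-iodo-2,2,6-trimethylhept-6-enoate
Conditions: TBSOTf (1.3 equiv), 2,6-lutidine (2 equiv), CH2Cl2, 0 °C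
Reagents that add atoms: tert-butyldimethylsilyl triflate CC(C)(C)[Si](C)(C)OS(=O)(=O)C(F)(F)F
Why: Silyl triflate silylation is the standard way to cap a carbinol next to a quaternary carbon, and it both blocks retro-aldol cleavage and installs the bulky group that steers step 12.

Step 5
Reactants: 7 methyl (3R,6E)-3-(tert-butyldimethylsilyloxy)-7-iodo-2,2,6-trimethylhept-6-enoate
Product: 8 (3R,6E)-3-(tert-butyldimethylsilyloxy)-7-iodo-2,2,6-trimethylhept-6-en-1-ol
Conditions: i-Bu2AlH (2.5 equiv), CH2Cl2, −78 to −20 °C; aq. potassium sodium tartrate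
Reagents that add atoms: none
Why: Full hydride reduction of the neopentyl ester to the primary alcohol is more dependable than stopping at the aldehyde, and it spares the iodide and the silyl ether.

Step 6
Reactants: 8 (3R,6E)-3-(tert-butyldimethylsilyloxy)-7-iodo-2,2,6-trimethylhept-6-en-1-ol
Product: 9 (3R,6E)-3-(tert-butyldimethylsilyloxy)-7-iodo-2,2,6-trimethylhept-6-enal
Conditions: Dess–Martin periodinane (1.3 equiv), CH2Cl2, rt
Reagents that add atoms: none
Why: Dess–Martin oxidation is mild, and the aldehyde has no α-hydrogen, so it can neither epimerise nor eliminate the β-silyloxy group.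

Step 7
Reactants: 9 (3R,6E)-3-(tert-butyldimethylsilyloxy)-7-iodo-2,2,6-trimethylhept-6-enal; 10 triethyl 4-phosphonocrotonate
Product: 12 ethyl (2E,4E,7R,10E)-7-(tert-butyldimethylsilyloxy)-11-iodo-6,6,10-trimethylundeca-2,4,10-trienoate, via lithiated phosphonate 11 (not isolated)
Conditions: 10 (1.5 equiv), LiN(SiMe3)2 (1.45 equiv), THF, −78 °C; then 9, −78 °C to rt
Reagents that add atoms: none
Why: In this vinylogous Horner–Wadsworth–Emmons olefination the stabilised allylic phosphonate anion reacts at the carbon next to phosphorus with the unenolisable aldehyde, and reversible addition favours the E alkene, giving the E,E-dienoate that holds C5–C8 and C17.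

Step 8
Reactants: 12 ethyl (2E,4E,7R,10E)-7-(tert-butyldimethylsilyloxy)-11-iodo-6,6,10-trimethylundeca-2,4,10-trienoate
Product: 13 (2E,4E,7R,10E)-7-(tert-butyldimethylsilyloxy)-11-iodo-6,6,10-trimethylundeca-2,4,10-trien-1-ol
Conditions: i-Bu2AlH (2.3 equiv), CH2Cl2, −78 °C; aq. potassium sodium tartrate
Reagents that add atoms: none
Why: 1,2-Reduction of a dienoate with i-Bu2AlH at low temperature gives the dienol without conjugate reduction or loss of alkene geometry.

Step 9
Reactants: 13 (2E,4E,7R,10E)-7-(tert-butyldimethylsilyloxy)-11-iodo-6,6,10-trimethylundeca-2,4,10-trien-1-ol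
Product: 14 (1E,5R,7E,9E)-5,11-bis(tert-butyldimethylsilyloxy)-1-iodo-2,6,6-trimethylundeca-1,7,9-triene
Conditions: TBSCl (1.2 equiv), imidazole (2 equiv), CH2Cl2, rt
Reagents that add atoms: tert-butyldimethylsilyl chloride CC(C)(C)[Si](C)(C)Cl
Why: This is a routine silylation, chosen because a silyl ether is a weaker Lewis base than a benzyl-type ether, should resist ionisation at the dienylic position in step 12, and leaves together with the C3 group in step 16.

Step 10
Reactants: 15 methyl hydrogen (R)-3-methylglutarate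
Product: 16 methyl (S)-5-chloro-3-methyl-5-oxopentanoate
Conditions: (COCl)2 (1.2 equiv), DMF (cat.), CH2Cl2, 0 °C to rt; concentrated and used crude
Reagents that add atoms: oxalyl chloride O=C(Cl)C(=O)Cl
Why: Acid chloride formation under Vilsmeier catalysis is mild, and the chloride is kept at or below rt and not distilled, so that ester/chloride interchange through a cyclic acyloxonium ion, which would swap the chain ends and erode C13, is avoided (the descriptor changes only because the priorities change).

Step 11
Reactants: 14 (1E,5R,7E,9E)-5,11-bis(tert-butyldimethylsilyloxy)-1-iodo-2,6,6-trimethylundeca-1,7,9-triene; 16 methyl (S)-5-chloro-3-methyl-5-oxopentanoate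
Product: 19 methyl (3R,6E,10R,12E,14E)-10,16-bis(tert-butyldimethylsilyloxy)-3,7,11,11-tetramethyl-5-oxohexadeca-6,12,14-trienoate, via alkenyllithium 17 (not isolated), via alkenylzinc chloride 18 (not isolated)
Conditions: t-BuLi (2.05 equiv), Et2O, −78 °C; ZnCl2 (1.1 equiv, THF), −78 to 0 °C; 16 (1.2 equiv), Pd(PPh3)4 (5 mol %), THF, 0 °C to rt
Reagents that add atoms: none
Why: Iodine–lithium exchange and transmetalation to zinc keep the alkene geometry, and the Pd-catalysed Negishi acylation joins the alkenylzinc to the acid chloride without touching the methyl ester or the product ketone, so the E-enone arises directly and no lactonisation-prone C11 carbinol is passed.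

Step 12
Reactants: 19 methyl (3R,6E,10R,12E,14E)-10,16-bis(tert-butyldimethylsilyloxy)-3,7,11,11-tetramethyl-5-oxohexadeca-6,12,14-trienoate
Product: 20 methyl (3R,5S,8R,9R,10R,13R)-3,17-bis(tert-butyldimethylsilyloxy)-11-oxolabd-6-en-15-oate (trans-fused; C20, C11, C17 and O3 on one face, H5, H8 and H9 on the other)
Conditions: Me2AlCl (2.5 equiv), CH2Cl2 (0.01 M), −40 °C to rt; aq. potassium sodium tartrate
Reagents that add atoms: none
Why: Me2AlCl binds the C11 carbonyl (the excess saturates the ester), lowers the enone LUMO and lets the s-cis C5–C8 diene add suprafacially to C9=C10 in one concerted, asynchronous [4+2] event that forms C5–C10 and C8–C9; the closest known class is the Lewis-acid-promoted type 1 intramolecular Diels–Alder reaction of 1,7,9-decatrienes with a terminal acyl activator, which is known to give trans-decalins with an angular methyl group. Ring B closes as the cyclohexene that contains both new bonds and the C6=C7 alkene, while ring A closes in the fused mode as the carbocycle made of the tether C1–C4 plus C5 and C10. C9 and C10 are coupled stereospecifically by the E-enone, in which C11 and C20 are cis, and C8 follows from the E,E-diene, whose outward groups C4 and C17 must end up cis. C5 relative to C10 is decided by the acyl-endo, tether-exo transition state, which gives the trans ring fusion and puts C11, C17 and C20 on one face. The absolute sense comes from C3, because the chair-like C1–C4 tether places the bulky silyloxy group equatorial and thereby selects one diene face. The step therefore needs endo and π-facial selectivity; the first is secured by the aluminium-bound carbonyl and the low temperature it allows, the second by the C3 silyl ether, and the geminal methyl groups on C4 compress the tether angle and raise the share of coiled conformers.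

Step 13
Reactants: 20 methyl (3R,5S,8R,9R,10R,13R)-3,17-bis(tert-butyldimethylsilyloxy)-11-oxolabd-6-en-15-oate
Product: 21 methyl (3R,5S,8R,9R,10R,13R)-3,17-bis(tert-butyldimethylsilyloxy)-11-hydroxylabd-6-en-15-oate (C11 epimers, both used)
Conditions: NaBH4 (1.5 equiv), MeOH–THF, −10 to 0 °C; pH 7 buffer; used at once
Reagents that add atoms: none
Why: Borohydride reduces the ketone chemoselectively beside the methyl ester, the new C11 centre is erased in step 15 so either epimer serves, and the cold neutral work-up and immediate use are meant to keep the δ-hydroxy ester from lactonising.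

Step 14
Reactants: 21 methyl (3R,5S,8R,9R,10R,13R)-3,17-bis(tert-butyldimethylsilyloxy)-11-hydroxylabd-6-en-15-oate
Product: 22 methyl (3R,5S,8R,9R,10R,13R)-3,17-bis(tert-butyldimethylsilyloxy)-11-(phenoxythiocarbonyloxy)labd-6-en-15-oate
Conditions: PhOC(S)Cl (1.5 equiv), DMAP (2 equiv), MeCN, rt
Reagents that add atoms: O-phenyl chlorothionoformate ClC(=S)Oc1ccccc1
Why: Acylation with the small, highly electrophilic chlorothionoformate under DMAP activation avoids the free alkoxide of a xanthate protocol, which would attack the C15 ester, and it is the usual first half of a Barton–McCombie deoxygenation of a secondary alcohol.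

Step 15
Reactants: 22 methyl (3R,5S,8R,9R,10R,13R)-3,17-bis(tert-butyldimethylsilyloxy)-11-(phenoxythiocarbonyloxy)labd-6-en-15-oate
Product: 23 methyl (3R,5S,8R,9R,10S,13R)-3,17-bis(tert-butyldimethylsilyloxy)labd-6-en-15-oate
Conditions: Bu3SnH (2 equiv), AIBN (0.2 equiv), toluene, 90 °C
Reagents that add atoms: none
Why: In this Barton–McCombie deoxygenation the stannyl radical adds to C=S and the released secondary C11 radical takes hydrogen from Bu3SnH faster than it could attack C6, a closure that would need a norbornane inside the trans-decalin, while C9 is not involved and keeps its configuration.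

Step 16
Reactants: 23 methyl (3R,5S,8R,9R,10S,13R)-3,17-bis(tert-butyldimethylsilyloxy)labd-6-en-15-oate
Product: 24 methyl (3R,5S,8R,9R,10S,13R)-3,17-dihydroxylabd-6-en-15-oate
Conditions: 48% aq. HF, MeCN, rt
Reagents that add atoms: none
Why: Fluoride-driven cleavage removes both silyl ethers, including the hindered C3 one, under mildly acidic conditions that leave the methyl ester and the isolated 6-ene intact.

Step 17
Reactants: 24 methyl (3R,5S,8R,9R,10S,13R)-3,17-dihydroxylabd-6-en-15-oate
Product: 26 methyl (3R,5S,9S,10R,13R)-3-hydroxy-17-oxolabd-7-en-15-oate, via labd-6-en-17-al 25 (not isolated)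
Conditions: TEMPO (0.1 equiv), PhI(OAc)2 (1.1 equiv), CH2Cl2, rt; then DBU (4 equiv), rt
Reagents that add atoms: none
Why: The bulky oxoammonium salt oxidises the primary C17 alcohol much faster than the neopentyl secondary C3 alcohol, and DBU then removes the doubly activated H8 to give a dienolate whose protonation at C6 moves the alkene into conjugation, which erases the transient C8 centre while the non-acidified C9 stays untouched.

Step 18
Reactants: 26 methyl (3R,5S,9S,10R,13R)-3-hydroxy-17-oxolabd-7-en-15-oate
Product: 27 methyl (3R,5S,9S,10S,13R)-3,17-dihydroxylabd-7-en-15-oate (CNP0313905.1)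
Conditions: NaBH4 (1 equiv), CeCl3·7H2O (1.1 equiv), MeOH, −20 to 0 °C
Reagents that add atoms: none
Why: In the Luche reduction the CeCl3-modified borohydride delivers hydride 1,2 to the enal only, leaving the alkene, the ester and all stereocentres unchanged.

Compound list
1 | pent-4-yn-1-ol | C#CCCCO | starting material
2 | dimethylaluminium (E)-5-(dimethylalumanyl)-4-methylpent-4-en-1-olate | C[Al](C)/C=C(\C)CCCO[Al](C)C | intermediate
3 | (E)-5-iodo-4-methylpent-4-en-1-ol | I/C=C(\C)CCCO | intermediate
4 | (E)-5-iodo-4-methylpent-4-enal | I/C=C(\C)CCC=O | intermediate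
5 | 1-methoxy-2-methyl-1-(trimethylsilyloxy)prop-1-ene | COC(O[Si](C)(C)C)=C(C)C | starting material
6 | methyl (3R,6E)-3-hydroxy-7-iodo-2,2,6-trimethylhept-6-enoate | I/C=C(\C)CC[C@@H](O)C(C)(C)C(=O)OC | intermediate
7 | methyl (3R,6E)-3-(tert-butyldimethylsilyloxy)-7-iodo-2,2,6-trimethylhept-6-enoate | I/C=C(\C)CC[C@@H](O[Si](C)(C)C(C)(C)C)C(C)(C)C(=O)OC | intermediate
8 | (3R,6E)-3-(tert-butyldimethylsilyloxy)-7-iodo-2,2,6-trimethylhept-6-en-1-ol | I/C=C(\C)CC[C@@H](O[Si](C)(C)C(C)(C)C)C(C)(C)CO | intermediate
9 | (3R,6E)-3-(tert-butyldimethylsilyloxy)-7-iodo-2,2,6-trimethylhept-6-enal | I/C=C(\C)CC[C@@H](O[Si](C)(C)C(C)(C)C)C(C)(C)C=O | intermediate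
10 | triethyl 4-phosphonocrotonate | CCOC(=O)/C=C/CP(=O)(OCC)OCC | starting material
11 | lithiated triethyl 4-phosphonocrotonate | [Li+].CCOC(=O)/C=C/[CH-]P(=O)(OCC)OCC | intermediate
12 | ethyl (2E,4E,7R,10E)-7-(tert-butyldimethylsilyloxy)-11-iodo-6,6,10-trimethylundeca-2,4,10-trienoate | I/C=C(\C)CC[C@@H](O[Si](C)(C)C(C)(C)C)C(C)(C)/C=C/C=C/C(=O)OCC | intermediate
13 | (2E,4E,7R,10E)-7-(tert-butyldimethylsilyloxy)-11-iodo-6,6,10-trimethylundeca-2,4,10-trien-1-ol | I/C=C(\C)CC[C@@H](O[Si](C)(C)C(C)(C)C)C(C)(C)/C=C/C=C/CO | intermediate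
14 | (1E,5R,7E,9E)-5,11-bis(tert-butyldimethylsilyloxy)-1-iodo-2,6,6-trimethylundeca-1,7,9-triene | I/C=C(\C)CC[C@@H](O[Si](C)(C)C(C)(C)C)C(C)(C)/C=C/C=C/CO[Si](C)(C)C(C)(C)C | intermediate
15 | methyl hydrogen (R)-3-methylglutarate | COC(=O)C[C@H](C)CC(=O)O | starting material
16 | methyl (S)-5-chloro-3-methyl-5-oxopentanoate | COC(=O)C[C@H](C)CC(=O)Cl | intermediate
17 | alkenyllithium from 14 (Li in place of I, E) | [Li]/C=C(\C)CC[C@@H](O[Si](C)(C)C(C)(C)C)C(C)(C)/C=C/C=C/CO[Si](C)(C)C(C)(C)C | intermediate
18 | alkenylzinc chloride from 17 (ZnCl in place of Li, E) | Cl[Zn]/C=C(\C)CC[C@@H](O[Si](C)(C)C(C)(C)C)C(C)(C)/C=C/C=C/CO[Si](C)(C)C(C)(C)C | intermediate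
19 | methyl (3R,6E,10R,12E,14E)-10,16-bis(tert-butyldimethylsilyloxy)-3,7,11,11-tetramethyl-5-oxohexadeca-6,12,14-trienoate | COC(=O)C[C@H](C)CC(=O)/C=C(\C)CC[C@@H](O[Si](C)(C)C(C)(C)C)C(C)(C)/C=C/C=C/CO[Si](C)(C)C(C)(C)C | intermediate
20 | methyl (3R,5S,8R,9R,10R,13R)-3,17-bis(tert-butyldimethylsilyloxy)-11-oxolabd-6-en-15-oate | COC(=O)C[C@H](C)CC(=O)[C@@H]1[C@H](CO[Si](C)(C)C(C)(C)C)C=C[C@@H]2C(C)(C)[C@H](O[Si](C)(C)C(C)(C)C)CC[C@@]12C | intermediate
21 | methyl (3R,5S,8R,9R,10R,13R)-3,17-bis(tert-butyldimethylsilyloxy)-11-hydroxylabd-6-en-15-oate (C11 epimers) | COC(=O)C[C@H](C)CC(O)[C@@H]1[C@H](CO[Si](C)(C)C(C)(C)C)C=C[C@@H]2C(C)(C)[C@H](O[Si](C)(C)C(C)(C)C)CC[C@@]12C | intermediate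
22 | methyl (3R,5S,8R,9R,10R,13R)-3,17-bis(tert-butyldimethylsilyloxy)-11-(phenoxythiocarbonyloxy)labd-6-en-15-oate (C11 epimers) | COC(=O)C[C@H](C)CC(OC(=S)Oc3ccccc3)[C@@H]1[C@H](CO[Si](C)(C)C(C)(C)C)C=C[C@@H]2C(C)(C)[C@H](O[Si](C)(C)C(C)(C)C)CC[C@@]12C | intermediate
23 | methyl (3R,5S,8R,9R,10S,13R)-3,17-bis(tert-butyldimethylsilyloxy)labd-6-en-15-oate | COC(=O)C[C@H](C)CC[C@@H]1[C@H](CO[Si](C)(C)C(C)(C)C)C=C[C@@H]2C(C)(C)[C@H](O[Si](C)(C)C(C)(C)C)CC[C@@]12C | intermediate
24 | methyl (3R,5S,8R,9R,10S,13R)-3,17-dihydroxylabd-6-en-15-oate | COC(=O)C[C@H](C)CC[C@@H]1[C@H](CO)C=C[C@@H]2C(C)(C)[C@H](O)CC[C@@]12C | intermediate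
25 | methyl (3R,5S,8R,9R,10S,13R)-3-hydroxy-17-oxolabd-6-en-15-oate | COC(=O)C[C@H](C)CC[C@@H]1[C@H](C=O)C=C[C@@H]2C(C)(C)[C@H](O)CC[C@@]12C | intermediate
26 | methyl (3R,5S,9S,10R,13R)-3-hydroxy-17-oxolabd-7-en-15-oate | COC(=O)C[C@H](C)CC[C@@H]1C(C=O)=CC[C@@H]2C(C)(C)[C@H](O)CC[C@@]12C | intermediate
27 | methyl (3R,5S,9S,10S,13R)-3,17-dihydroxylabd-7-en-15-oate | COC(=O)C[C@H](C)CC[C@@H]1C(CO)=CC[C@@H]2C(C)(C)[C@H](O)CC[C@@]12C | target

Total step count: 18. Longest linear sequence: 17 steps (steps 1–9 and 11–18); step 10 lies on the side branch.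

Steps most likely to fail

Step 12 (cycloaddition). Bond formation between the β,β-disubstituted enone carbon C10 and the neopentyl diene terminus C5 may be slow. That would leave time for geometric isomerisation of the enone, for ionisation of the dienylic silyl ether by the Lewis acid, and for erosion of endo or facial selectivity, since the equatorial preference of the C3 group next to two methyl groups is modest. In the fallback the neutral aluminium complex is replaced by a cationic dienophile. Setting out from 19, ketalisation with 1,2-bis(trimethylsilyloxy)ethane and catalytic TMSOTf (CH2Cl2, −78 °C) should give the 5,5-ethylenedioxy trienoate F1 without moving the double bond. A further charge of TMSOTf opens the dioxolane reversibly to an oxygen-stabilised allyl cation, a far stronger dienophile. The ionic intramolecular Diels–Alder reaction should then form the same C5–C10 and C8–C9 bonds well below 0 °C to give the 11,11-ethylenedioxy labd-6-enoate F2. PPTS in wet acetone releases the ketone, and the route is rejoined at 20.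

Step 14 (thioacylation of the C11 carbinol). Attack of O11 on the C15 ester with loss of methanol (δ-lactonisation) may outrun a slow acylation of the crowded carbinol, already during step 13 or here. In the fallback lactonisation is accepted and used. Setting out from 21, PPTS in warm toluene drives it fully to the 15,11-lactone F3, which is stable and can be purified. KOH (1 equiv) in aq. THF opens it, and drying gives the potassium 11-hydroxy-15-carboxylate F4, whose carboxylate cannot be attacked by O11. NaH, then CS2, then excess MeI in THF–DMF caps O11 as the xanthate before the carboxylate is methylated, giving the S-methyl xanthate methyl ester F5. Bu3SnH/AIBN as in step 15 then returns to 23.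

Step 11 (acylation of the alkenylzinc). Several things may lower the quality of the trienone:
- incomplete iodine–lithium exchange;
- protonation or homocoupling of the alkenylmetal;
- ester/chloride interchange in the acid chloride;
- isomerisation of the enone double bond.

In the fallback the C9–C11 bond is made by carbonyl addition in place of cross-coupling. Setting out from 15, EtSH/DCC/DMAP gives the S-ethyl thioester F6. Et3SiH with Pd on carbon (Fukuyama reduction) then gives methyl (R)-3-methyl-5-oxopentanoate F7, with no acid chloride involved. Nozaki–Hiyama–Kishi coupling of F7 with iodide 14 (CrCl2, catalytic NiCl2, DMF–THF) tolerates the ester and gives the C11 allylic alcohol F8 as an epimer mixture. This is oxidised at once with Dess–Martin periodinane to rejoin the route at 19.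

Further compounds
F1 | step 12 | methyl (3R,6E,10R,12E,14E)-10,16-bis(tert-butyldimethylsilyloxy)-5,5-ethylenedioxy-3,7,11,11-tetramethylhexadeca-6,12,14-trienoate | COC(=O)C[C@H](C)CC1(OCCO1)/C=C(\C)CC[C@@H](O[Si](C)(C)C(C)(C)C)C(C)(C)/C=C/C=C/CO[Si](C)(C)C(C)(C)C
F2 | step 12 | methyl 3,17-bis(tert-butyldimethylsilyloxy)-11,11-ethylenedioxylabd-6-en-15-oate (ring configuration as in 20) | COC(=O)C[C@H](C)CC1(OCCO1)[C@@H]2[C@H](CO[Si](C)(C)C(C)(C)C)C=C[C@@H]3C(C)(C)[C@H](O[Si](C)(C)C(C)(C)C)CC[C@@]23C
F3 | step 14 | 3,17-bis(tert-butyldimethylsilyloxy)labd-6-en-15,11-olide (C11 epimers, other centres as in 21) | C[C@H]1CC(=O)OC(C1)[C@@H]2[C@H](CO[Si](C)(C)C(C)(C)C)C=C[C@@H]3C(C)(C)[C@H](O[Si](C)(C)C(C)(C)C)CC[C@@]23C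
F4 | step 14 | potassium 3,17-bis(tert-butyldimethylsilyloxy)-11-hydroxylabd-6-en-15-oate (C11 epimers) | [K+].[O-]C(=O)C[C@H](C)CC(O)[C@@H]1[C@H](CO[Si](C)(C)C(C)(C)C)C=C[C@@H]2C(C)(C)[C@H](O[Si](C)(C)C(C)(C)C)CC[C@@]12C
F5 | step 14 | methyl 3,17-bis(tert-butyldimethylsilyloxy)-11-[(methylsulfanyl)thiocarbonyloxy]labd-6-en-15-oate (C11 epimers) | COC(=O)C[C@H](C)CC(OC(=S)SC)[C@@H]1[C@H](CO[Si](C)(C)C(C)(C)C)C=C[C@@H]2C(C)(C)[C@H](O[Si](C)(C)C(C)(C)C)CC[C@@]12C
F6 | step 11 | methyl 5-(ethylsulfanyl)-3-methyl-5-oxopentanoate (C3 arrangement as in 15) | COC(=O)C[C@H](C)CC(=O)SCC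
F7 | step 11 | methyl (R)-3-methyl-5-oxopentanoate | COC(=O)C[C@H](C)CC=O
F8 | step 11 | methyl (3R,6E,10R,12E,14E)-10,16-bis(tert-butyldimethylsilyloxy)-5-hydroxy-3,7,11,11-tetramethylhexadeca-6,12,14-trienoate (C5 epimers) | COC(=O)C[C@H](C)CC(O)/C=C(\C)CC[C@@H](O[Si](C)(C)C(C)(C)C)C(C)(C)/C=C/C=C/CO[Si](C)(C)C(C)(C)C
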